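The vessel takes in Q at a steady rate while E is held; on Z, Q and G form J, and part of Z is held as D.

| flask | Q | E | Z | remark | time |
|---|---|---|---|---|---|
| elm | 0.050 M (fed, over 1.0 h) | 2 mM (held) | 0.069 mol% | run made earlier; the fed solution adds 0.25 times the starting volume |  |
| birch | 0.050 M (fed, over 1.0 h) | 2 mM (held) | 0.59 mol% | run made earlier; the fed solution adds 0.25 times the starting volume |  |
| noon | 0.050 M (fed, over 1.0 h) | 2.0 mM (held) | 0.06 mol% | the fed solution adds 0.25 times the starting volume | 1.0 h |
| spring | 0.050 M (fed, over 1.0 h) | 2.0 mM (held) | 0.12 mol% | the fed solution adds 0.25 times the starting volume | 1.0 h |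
| winter | 0.050 M (fed, over 1.0 h) | 2.0 mM (held) | 0.25 mol% | the fed solution adds 0.25 times the starting volume | 1.0 h |
| autumn | 0.050 M (fed, over 1.0 h) | 2.0 mM (held) | 0.5 mol% | the fed solution adds 0.25 times the starting volume | 1.0 h |

- elm (time / min: J / %, Q / %): 8.00: 1.5, 11.0; 15.0: 3.3, 22.1; 25.0: 5.7, 35.9; 30.0: 6.6, 41.8
- birch (time / min: J / %, Q / %): 4.00: 0.8, 5.2; 10.0: 6.7, 9.8; 20.0: 14.2, 19.1; 30.0: 24.3, 27.2

(each reading ± 1 percentage point)

- amounts and yields of J count D too
- charges are per starting volume, the dose included; the dosed solution carries all of it
- at the start none of G is dissolved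
- the earlier runs were read with a standard deviation of 1 percentage point
- steps that have been proposed: E <-> G; Q + G + Z -> Z + J; Z + J <-> D; G -> L
- percentages count the whole charge, also what has not yet gone in
- "hardly changes" means that all values lie within two and a half points (for a concentration: within two and a half percent of the largest)

* amount of J at the end, in percent of the Q charged for noon, spring, winter, autumn, in this order
* how the row runs (falls all the way / rises all the way / hardly changes / rises, then falls / falls, then rises)

In elm, Q builds up roughly evenly from nothing, so its time integral is about half of Q times t. From the readings at 30.0 min: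

k = 2 J / (Q t) = 0.632 h⁻¹

This capture constant k, the share of standing Q turned into J per hour, is a pseudo-first-order constant. As a reading, it carries the scatter of 1 percentage point.

In the first extreme, k stays constant through the run and scales with the loading of Z. Integrating feed minus capture then gives the share of the charge present as J at the end of the feed, with t_f the dosing time:

J_A = 1 − (1 − e^(−k t_f)) / (k t_f)

Noon has k = 0.549 h⁻¹, so J_A = 23.1%. Autumn has k = 4.58 h⁻¹, so J_A = 78.4%.

In the second extreme, J forms for the whole hour at birch's late slope, 0.528 h⁻¹ of the charge. Birch has a higher loading than any flask in the row. This gives: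

J_B = 52.8%

At the end of noon, the first extreme needs 0.422 h⁻¹, less than birch's slope, so noon should lie just under J_A. Autumn's first extreme needs 0.989 h⁻¹, more than that slope, so autumn should lie under J_B. My reckoning is therefore a rising row from just under 23.1% to just under 52.8%.

The forecast gave 13%, 21%, 32% and 45%, a row that rises all the way, and said “the row should still rise throughout”. Its noon value is lower than this reckoning.

The flask gives 21.9%, 30.8%, 40.9% and 50.0%; the row rises all the way.

    E ⇌ G, rate k1*(csat - [G]) (kL = 0.00500 s⁻¹)
    Q + G + Z → Z + J (k = 5100 M⁻² s⁻¹)
    Z + J ⇌ D, settled at all times (K = 49.0 M⁻¹)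
    G → L (k = 7.80 × 10⁻⁶ s⁻¹)

Elm's k of 0.632 h⁻¹, scaled to autumn as 4.58 h⁻¹, gave 78.4%, but autumn reaches 50.0%. The pace of the crossing of E to G and the one-hour reading act together there: a fast crossing gives 73.3% in the same hour, and a reading ten times later gives 100%. In noon, where elm's k gave 23.1% and the flask gives 21.9%, the pace of the crossing is a part of what holds J back: a fast crossing adds 6.5 points, taking J to 28.5%.

(The readings come from a simulation on assumed constants.)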